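**Retrosynthetic overview** (locants: oxane ring O1, C2 aryl, C3, C4 hydroxyl, C5, C6 arylethyl; side chain C1'=C2', C3' on C3, C4' hydroxyl, C5'–C7')

- The target arises from a tetra-TIPS-protected oxan-4-one by axial-selective ketone reduction at C4 and fluoride removal of four aryl silyl ethers.
- The oxan-4-one arises in one flask from an (S)-terminal epoxide (C5–C6–O1) and an α-arylidene γ-butyrolactone (C2–C3–C4 plus the whole side chain): reductive lithiation reverses the polarity of C5, C4–C5 forms by acyl substitution, and O1–C2 forms by oxa-Michael addition. The oxane is the only ring of the target and is closed last.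
- Enabling feature: O1–C6–C5 maps onto a terminal epoxide; C2 is benzylic and β to C4, so with C4 as a ketone the O1–C2 ether is a reversible oxa-Michael bond; the C4' oxygen stands γ to C4 (C4–C3–C3'–C4'–O), so C4 can be carried as the carbonyl of a temporary γ-lactone ring that the key step opens.
- The arylidene lactone arises from aldol condensation of a trans-β-styryl-γ-alkyl lactone, made by copper-catalysed anti addition of an (E)-styryl Grignard reagent to an (S)-butenolide, itself made from a second (S)-epoxide.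
- Stereochemistry: C6 and C4' are bought as (S)-epichlorohydrin; C3' is relayed from C4', C2 and C3 from C6 under thermodynamic control, and C4 from the ring conformation.

Key step: step 12

Abbreviations: TIPS = tri(propan-2-yl)silyl; "4-(TIPSO)phenyl" = 4-[tri(propan-2-yl)silyloxy]phenyl.

**Step 1**
Reactants: 1 4-hydroxybenzaldehyde
Product: 2 4-(TIPSO)benzaldehyde
Conditions: i-Pr3SiCl, imidazole, DMF, rt
Reagents that add atoms: chlorotri(propan-2-yl)silane, CC(C)[Si](Cl)(C(C)C)C(C)C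
Why: Imidazole-mediated O-silylation of the phenol; the bulky aryl TIPS ether is chosen because it should survive the Grignard, organolithium and alkoxide steps and fall to fluoride at the end.

**Step 2**
Reactants: 2 4-(TIPSO)benzaldehyde
Product: 3 (E)-1-(2-iodoethenyl)-4-(TIPSO)benzene
Conditions: CHI3 (2 equiv), CrCl2 (6 equiv), THF, 0 °C → rt
Reagents that add atoms: iodoform, IC(I)I
Why: Takai olefination, in which the geminal dichromium species formed from iodoform and divalent chromium adds to the aldehyde and eliminates anti, which should give the (E)-iodoalkene.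

**Step 3**
Reactants: 2 4-(TIPSO)benzaldehyde
Product: 4 [4-(TIPSO)phenyl]methanol
Conditions: NaBH4, MeOH, 0 °C
Reagents that add atoms: none
Why: Borohydride reduction of an aromatic aldehyde to the benzylic alcohol; no stereocentre is formed.

**Step 4**
Reactants: 4 [4-(TIPSO)phenyl]methanol
Product: 5 1-(chloromethyl)-4-(TIPSO)benzene
Conditions: SOCl2, pyridine, CH2Cl2, 0 °C
Reagents that add atoms: thionyl chloride, O=S(Cl)Cl
Why: Chlorodehydroxylation of an electron-rich benzylic alcohol with pyridine-buffered thionyl chloride, conditions the aryl silyl ether should tolerate.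

**Step 5**
Reactants: 5 1-(chloromethyl)-4-(TIPSO)benzene; 6 (S)-epichlorohydrin
Product: 9 (2S)-2-{2-[4-(TIPSO)phenyl]ethyl}oxirane, via benzylic Grignard reagent 7 (not isolated), via chlorohydrin 8 (not isolated)
Conditions: Mg, Et2O, 0 °C (slow addition); CuI (10 mol %), 6, −40 → 0 °C; aq. NH4Cl; crude 8, NaH, THF, 0 °C → rt
Reagents that add atoms: none
Why: Grignard formation, CuI-catalysed opening of the epoxide at its unsubstituted carbon and Williamson-type closure of the chloro alkoxide; no bond to the stereocentre is broken, so the bought (S) configuration becomes C6 of the target.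

**Step 6**
Reactants: 10 4-(2-bromoethyl)phenol
Product: 11 1-(2-bromoethyl)-4-(TIPSO)benzene
Conditions: i-Pr3SiCl, imidazole, CH2Cl2, rt
Reagents that add atoms: chlorotri(propan-2-yl)silane, CC(C)[Si](Cl)(C(C)C)C(C)C
Why: Imidazole-mediated O-silylation of the phenol under conditions too weakly basic to disturb the primary bromide.

**Step 7**
Reactants: 11 1-(2-bromoethyl)-4-(TIPSO)benzene; 6 (S)-epichlorohydrin
Product: 14 (2S)-2-{3-[4-(TIPSO)phenyl]propyl}oxirane, via arylethyl Grignard reagent 12 (not isolated), via chlorohydrin 13 (not isolated)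
Conditions: Mg, THF, rt; CuI (10 mol %), 6, −40 → 0 °C; aq. NH4Cl; crude 13, NaH, THF, 0 °C → rt
Reagents that add atoms: none
Why: The same CuI-catalysed Grignard opening and ring closure as in step 5; the untouched (S) centre becomes C4' of the target.

**Step 8**
Reactants: 14 (2S)-2-{3-[4-(TIPSO)phenyl]propyl}oxirane; 15 (phenylsulfanyl)acetic acid
Product: 18 (5S)-3-(phenylsulfanyl)-5-{3-[4-(TIPSO)phenyl]propyl}oxolan-2-one (mixture of C3 epimers), via dilithiated thioacetate 16 (not isolated), via hydroxy acid 17 (not isolated)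
Conditions: 15, LiN(i-Pr)2 (2.1 equiv per 15), THF, 0 °C; 14, 0 °C → rt; 1 M HCl; TsOH·H2O (5 mol %), toluene, 60 °C
Reagents that add atoms: none
Why: Opening of the terminal epoxide at its CH2 carbon by the α-thio carboxylate dianion followed by acid-catalysed lactonisation of the γ-hydroxy acid; the carbinol centre is retained and the sulfur-bearing centre forms as an inconsequential mixture.

**Step 9**
Reactants: 18 (5S)-3-(phenylsulfanyl)-5-{3-[4-(TIPSO)phenyl]propyl}oxolan-2-one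
Product: 20 (5S)-5-{3-[4-(TIPSO)phenyl]propyl}furan-2(5H)-one, via sulfoxide 19 (not isolated)
Conditions: mCPBA (1.0 equiv), CH2Cl2, −78 °C; then CaCO3, toluene, 110 °C
Reagents that add atoms: none
Why: Sulfide oxidation and thermal syn-elimination of benzenesulfenic acid (sulfoxide pyrolysis) toward the only β-hydrogens should give the butenolide, and the neutral conditions avoid deprotonation at C5.

**Step 10**
Reactants: 20 (5S)-5-{3-[4-(TIPSO)phenyl]propyl}furan-2(5H)-one; 3 (E)-1-(2-iodoethenyl)-4-(TIPSO)benzene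
Product: 23 (4S,5S)-4-{(E)-2-[4-(TIPSO)phenyl]ethenyl}-5-{3-[4-(TIPSO)phenyl]propyl}oxolan-2-one, via alkenylmagnesium chloride 21 (not isolated), via silyl ketene acetal 22 (not isolated)
Conditions: 3, i-PrMgCl·LiCl, THF, 0 °C → rt; CuBr·SMe2 (10 mol %), Me3SiCl (2 equiv), −78 °C; 20, −78 → −40 °C; aq. NH4Cl
Reagents that add atoms: none
Why: Iodine–magnesium exchange with retention of alkene geometry and copper-catalysed, chlorosilane-accelerated conjugate addition; the alkenyl group adds to the butenolide face anti to the C5 substituent, which sets C3' of the target (trans lactone).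

**Step 11**
Reactants: 23 (4S,5S)-4-{(E)-2-[4-(TIPSO)phenyl]ethenyl}-5-{3-[4-(TIPSO)phenyl]propyl}oxolan-2-one; 2 4-(TIPSO)benzaldehyde
Product: 26 (3E,4R,5S)-3-{[4-(TIPSO)phenyl]methylidene}-4-{(E)-2-[4-(TIPSO)phenyl]ethenyl}-5-{3-[4-(TIPSO)phenyl]propyl}oxolan-2-one, via lithium enolate 24 (not isolated), via lithium aldolate 25 (not isolated)
Conditions: LiN(SiMe3)2, THF, −78 °C; 2; then MsCl, Et3N, −78 °C → rt
Reagents that add atoms: none
Why: Aldol addition of the lactone enolate to the aldehyde followed by mesylation and amine-induced elimination through the activated benzylic position (aldol condensation); the two transient centres vanish and the geometry of the new alkene is inconsequential because step 12 is stereoconvergent.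

**Step 12**
Reactants: 26 (3E,4R,5S)-3-{[4-(TIPSO)phenyl]methylidene}-4-{(E)-2-[4-(TIPSO)phenyl]ethenyl}-5-{3-[4-(TIPSO)phenyl]propyl}oxolan-2-one; 9 (2S)-2-{2-[4-(TIPSO)phenyl]ethyl}oxirane
Product: 29 (2S,3R,6S)-3-{(1E,3R,4S)-4-hydroxy-1,7-bis[4-(TIPSO)phenyl]hept-1-en-3-yl}-2-[4-(TIPSO)phenyl]-6-{2-[4-(TIPSO)phenyl]ethyl}oxan-4-one, via β-lithioalkoxide 27 (not isolated), via δ-hydroxy enone 28 (not isolated)
Conditions: 9 (1.3 equiv), lithium 4,4'-di-tert-butylbiphenylide (LiDBB, 2.5 equiv), THF, −78 °C, 15 min; 26 (1.0 equiv), −78 °C, 1 h; i-PrOH (6 equiv), −78 → 0 °C; aq. NH4Cl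
Reagents that add atoms: none
Why: Proposed new method: two equivalents of LiDBB cleave the primary C–O bond of the epoxide and turn the normally electrophilic C5 into the carbanion of β-lithioalkoxide 27 (polarity reversal, C6 untouched), which attacks the lactone carbonyl C4 of 26 to give a lithium lactolate; on warming with i-PrOH this opens to δ-hydroxy enone 28, whose C6 alkoxide adds to the benzylic β-carbon C2. The closest known reaction types are the trapping of epoxide-derived β-lithioalkoxides with carbonyl electrophiles, the mono-addition of organolithiums to γ-lactones and the alkoxide-mediated oxa-Michael cyclisation of δ-hydroxy β-aryl enones to 2,6-cis-oxan-4-ones; new is their merger in one flask with an α-arylidene lactone as acyl donor. One ring is closed, the oxane, by 6-endo-trig conjugate addition, while the temporary lactone ring is opened and releases the C4' hydroxyl without a protecting group. C2 is controlled by the bought C6 centre, because the reversible oxa-Michael addition should funnel both alkene isomers of 26 into the chair with the 2-aryl and 6-arylethyl groups equatorial (2,6-cis), and C3 is controlled by enolate equilibration to the equatorial position trans to the aryl group; C3', C4' and C6 are not touched. The step needs mono-1,2-addition rather than 1,4- or double addition, which the hard alkyllithium, the fully substituted α-carbon and electron-rich β-aryl group of 26 and the persistence of the lactolate at −78 °C should secure; it also needs closure through O1 rather than the freed C4' alkoxide, which can only close by a disfavoured 5-endo-trig path or a reversible hemiketal.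

**Step 13**
Reactants: 29 the oxan-4-one of step 12
Product: 30 (2S,3S,4S,6S)-3-{(1E,3R,4S)-4-hydroxy-1,7-bis[4-(TIPSO)phenyl]hept-1-en-3-yl}-2-[4-(TIPSO)phenyl]-6-{2-[4-(TIPSO)phenyl]ethyl}oxan-4-ol
Conditions: LiBH(s-Bu)3 (3 equiv), THF, −78 °C; aq. NH4Cl
Reagents that add atoms: none
Why: Ketone reduction under steric approach control, in which the bulky trialkylborohydride attacks the chair oxan-4-one along the equatorial trajectory and should give the axial C4 hydroxyl cis to the equatorial C3 substituent (4S).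

**Step 14**
Reactants: 30 the tetra-TIPS oxan-4-ol of step 13
Product: 31 (2S,3S,4S,6S)-3-[(1E,3R,4S)-4-hydroxy-1,7-bis(4-hydroxyphenyl)hept-1-en-3-yl]-2-(4-hydroxyphenyl)-6-[2-(4-hydroxyphenyl)ethyl]oxan-4-ol (CNP0132332.1)
Conditions: Bu4NF (6 equiv), AcOH (6 equiv), THF, 0 °C → rt
Reagents that add atoms: none
Why: Fluoride-induced cleavage of the four aryl silyl ethers, buffered with acetic acid so that the styrene and the benzylic ether at C2 are not exposed to free phenoxide or strong acid; no stereocentre is touched.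

**Compound list**

1 | 4-hydroxybenzaldehyde | O=Cc1ccc(O)cc1 | starting material
2 | 4-(TIPSO)benzaldehyde | O=Cc1ccc(O[Si](C(C)C)(C(C)C)C(C)C)cc1 | intermediate
3 | (E)-1-(2-iodoethenyl)-4-(TIPSO)benzene | I/C=C/c1ccc(O[Si](C(C)C)(C(C)C)C(C)C)cc1 | intermediate
4 | [4-(TIPSO)phenyl]methanol | OCc1ccc(O[Si](C(C)C)(C(C)C)C(C)C)cc1 | intermediate
5 | 1-(chloromethyl)-4-(TIPSO)benzene | ClCc1ccc(O[Si](C(C)C)(C(C)C)C(C)C)cc1 | intermediate
6 | (S)-epichlorohydrin | ClC[C@@H]1CO1 | starting material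
7 | [4-(TIPSO)benzyl]magnesium chloride | Cl[Mg]Cc1ccc(O[Si](C(C)C)(C(C)C)C(C)C)cc1 | intermediate
8 | (2S)-1-chloro-4-[4-(TIPSO)phenyl]butan-2-ol | ClC[C@@H](O)CCc1ccc(O[Si](C(C)C)(C(C)C)C(C)C)cc1 | intermediate
9 | (2S)-2-{2-[4-(TIPSO)phenyl]ethyl}oxirane | CC(C)[Si](Oc1ccc(CC[C@H]2CO2)cc1)(C(C)C)C(C)C | intermediate
10 | 4-(2-bromoethyl)phenol | Oc1ccc(CCBr)cc1 | starting material
11 | 1-(2-bromoethyl)-4-(TIPSO)benzene | BrCCc1ccc(O[Si](C(C)C)(C(C)C)C(C)C)cc1 | intermediate
12 | {2-[4-(TIPSO)phenyl]ethyl}magnesium bromide | Br[Mg]CCc1ccc(O[Si](C(C)C)(C(C)C)C(C)C)cc1 | intermediate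
13 | (2S)-1-chloro-5-[4-(TIPSO)phenyl]pentan-2-ol | ClC[C@@H](O)CCCc1ccc(O[Si](C(C)C)(C(C)C)C(C)C)cc1 | intermediate
14 | (2S)-2-{3-[4-(TIPSO)phenyl]propyl}oxirane | CC(C)[Si](Oc1ccc(CCC[C@H]2CO2)cc1)(C(C)C)C(C)C | intermediate
15 | (phenylsulfanyl)acetic acid | OC(=O)CSc1ccccc1 | starting material
16 | lithium 2-lithio-2-(phenylsulfanyl)acetate | [Li]OC(=O)C([Li])Sc1ccccc1 | intermediate
17 | (4S)-4-hydroxy-2-(phenylsulfanyl)-7-[4-(TIPSO)phenyl]heptanoic acid (C2 epimers) | OC(=O)C(Sc1ccccc1)C[C@@H](O)CCCc1ccc(O[Si](C(C)C)(C(C)C)C(C)C)cc1 | intermediate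
18 | (5S)-3-(phenylsulfanyl)-5-{3-[4-(TIPSO)phenyl]propyl}oxolan-2-one (C3 epimers) | O=C1C(Sc2ccccc2)C[C@H](CCCc2ccc(O[Si](C(C)C)(C(C)C)C(C)C)cc2)O1 | intermediate
19 | (5S)-3-(phenylsulfinyl)-5-{3-[4-(TIPSO)phenyl]propyl}oxolan-2-one (isomer mixture) | O=C1C(S(=O)c2ccccc2)C[C@H](CCCc2ccc(O[Si](C(C)C)(C(C)C)C(C)C)cc2)O1 | intermediate
20 | (5S)-5-{3-[4-(TIPSO)phenyl]propyl}furan-2(5H)-one | O=C1C=C[C@H](CCCc2ccc(O[Si](C(C)C)(C(C)C)C(C)C)cc2)O1 | intermediate
21 | {(E)-2-[4-(TIPSO)phenyl]ethenyl}magnesium chloride | Cl[Mg]/C=C/c1ccc(O[Si](C(C)C)(C(C)C)C(C)C)cc1 | intermediate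
22 | trimethylsilyl ketene acetal of lactone 23 | C[Si](C)(C)OC1=C[C@@H](/C=C/c2ccc(O[Si](C(C)C)(C(C)C)C(C)C)cc2)[C@H](CCCc2ccc(O[Si](C(C)C)(C(C)C)C(C)C)cc2)O1 | intermediate
23 | (4S,5S)-4-{(E)-2-[4-(TIPSO)phenyl]ethenyl}-5-{3-[4-(TIPSO)phenyl]propyl}oxolan-2-one | O=C1C[C@@H](/C=C/c2ccc(O[Si](C(C)C)(C(C)C)C(C)C)cc2)[C@H](CCCc2ccc(O[Si](C(C)C)(C(C)C)C(C)C)cc2)O1 | intermediate
24 | lithium enolate of lactone 23 | [Li]OC1=C[C@@H](/C=C/c2ccc(O[Si](C(C)C)(C(C)C)C(C)C)cc2)[C@H](CCCc2ccc(O[Si](C(C)C)(C(C)C)C(C)C)cc2)O1 | intermediate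
25 | lithium aldolate of 23 with 2 (isomer mixture at the two new centres) | O=C1C(C(O[Li])c2ccc(O[Si](C(C)C)(C(C)C)C(C)C)cc2)[C@@H](/C=C/c2ccc(O[Si](C(C)C)(C(C)C)C(C)C)cc2)[C@H](CCCc2ccc(O[Si](C(C)C)(C(C)C)C(C)C)cc2)O1 | intermediate
26 | (3E,4R,5S)-3-{[4-(TIPSO)phenyl]methylidene}-4-{(E)-2-[4-(TIPSO)phenyl]ethenyl}-5-{3-[4-(TIPSO)phenyl]propyl}oxolan-2-one | O=C1/C(=C/c2ccc(O[Si](C(C)C)(C(C)C)C(C)C)cc2)[C@@H](/C=C/c2ccc(O[Si](C(C)C)(C(C)C)C(C)C)cc2)[C@H](CCCc2ccc(O[Si](C(C)C)(C(C)C)C(C)C)cc2)O1 | intermediate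
27 | lithium 1-lithio-4-[4-(TIPSO)phenyl]butan-2-olate (carbinol centre as in 9) | [Li]C[C@@H](O[Li])CCc1ccc(O[Si](C(C)C)(C(C)C)C(C)C)cc1 | intermediate
28 | (1E,5S)-5-hydroxy-2-{(1E,3R,4S)-4-hydroxy-1,7-bis[4-(TIPSO)phenyl]hept-1-en-3-yl}-1,7-bis[4-(TIPSO)phenyl]hept-1-en-3-one (present as its lithium alkoxides) | O=C(C[C@@H](O)CCc1ccc(O[Si](C(C)C)(C(C)C)C(C)C)cc1)/C(=C/c1ccc(O[Si](C(C)C)(C(C)C)C(C)C)cc1)[C@@H](/C=C/c1ccc(O[Si](C(C)C)(C(C)C)C(C)C)cc1)[C@@H](O)CCCc1ccc(O[Si](C(C)C)(C(C)C)C(C)C)cc1 | intermediate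
29 | (2S,3R,6S)-3-{(1E,3R,4S)-4-hydroxy-1,7-bis[4-(TIPSO)phenyl]hept-1-en-3-yl}-2-[4-(TIPSO)phenyl]-6-{2-[4-(TIPSO)phenyl]ethyl}oxan-4-one | CC(C)[Si](Oc1ccc(/C=C/[C@H]([C@@H]2[C@@H](c3ccc(O[Si](C(C)C)(C(C)C)C(C)C)cc3)O[C@@H](CCc3ccc(O[Si](C(C)C)(C(C)C)C(C)C)cc3)CC2=O)[C@@H](O)CCCc2ccc(O[Si](C(C)C)(C(C)C)C(C)C)cc2)cc1)(C(C)C)C(C)C | intermediate
30 | (2S,3S,4S,6S)-3-{(1E,3R,4S)-4-hydroxy-1,7-bis[4-(TIPSO)phenyl]hept-1-en-3-yl}-2-[4-(TIPSO)phenyl]-6-{2-[4-(TIPSO)phenyl]ethyl}oxan-4-ol | CC(C)[Si](Oc1ccc(/C=C/[C@H]([C@@H]2[C@@H](c3ccc(O[Si](C(C)C)(C(C)C)C(C)C)cc3)O[C@@H](CCc3ccc(O[Si](C(C)C)(C(C)C)C(C)C)cc3)C[C@@H]2O)[C@@H](O)CCCc2ccc(O[Si](C(C)C)(C(C)C)C(C)C)cc2)cc1)(C(C)C)C(C)C | intermediate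
31 | (2S,3S,4S,6S)-3-[(1E,3R,4S)-4-hydroxy-1,7-bis(4-hydroxyphenyl)hept-1-en-3-yl]-2-(4-hydroxyphenyl)-6-[2-(4-hydroxyphenyl)ethyl]oxan-4-ol | Oc1ccc(/C=C/[C@H]([C@@H]2[C@@H](c3ccc(O)cc3)O[C@@H](CCc3ccc(O)cc3)C[C@@H]2O)[C@@H](O)CCCc2ccc(O)cc2)cc1 | target

**Step count and risks**

Total step count: 14. Longest linear sequence: 9 steps (steps 6 to 14, from 4-(2-bromoethyl)phenol 10).

Steps most likely to fail:

Step 12. The alkyllithium may add twice to the lactone or act on it as a base instead of giving clean mono-acylation, or the lactolate may fail to open and close through O1. The fallback uses known, stepwise chemistry with the side-chain oxygen masked; it sets out from 26 and 9 and comes back at 29. Lactone 26 would be opened by Weinreb aminolysis (Me3Al, MeNH(OMe)·HCl, CH2Cl2, 0 °C) to the γ-hydroxy N-methoxy-N-methyl amide F1. This would be silylated at once (Et3SiCl, imidazole, DMF) to the triethylsilyl ether F2. The β-lithioalkoxide 27, made from 9 as in step 12, would be added to F2 at −78 °C, where the chelated tetrahedral adduct prevents over-addition, and work-up should give the isolated δ-hydroxy enone F3. Separate treatment of F3 with KOt-Bu (0.2 equiv) in THF at 0 °C should effect the precedented equilibrating oxa-Michael cyclisation to the oxan-4-one triethylsilyl ether F4. PPTS in MeOH would then remove the secondary silyl ether and give 29.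

Step 13. Hydride may be delivered from the wrong face, or the reduction may stall, because the free C4' hydroxyl can tie up the C4 ketone as a five-membered hemiketal or direct the reagent as its alkoxide. The fallback sets out from 29 and comes back at 31. Silylation of 29 (Et3SiCl, imidazole, DMF) would give the oxan-4-one triethylsilyl ether F4, a plain 3-substituted oxan-4-one. Reduction with KBH(s-Bu)3 in THF at −78 °C should then give the axial alcohol F5 under pure steric approach control. The fluoride treatment of step 14 (Bu4NF, AcOH, THF) would remove all five silyl groups and give 31.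

Step 10. The iodine–magnesium exchange may be incomplete, or the basic organometallic may abstract the C5 proton of the butenolide, which would erode the bought configuration. The fallback sets out from 3 and 20 and comes back at 23. Miyaura borylation of 3 (B2pin2, PdCl2(PPh3)2, PPh3, KOPh, toluene, 50 °C) would give the (E)-alkenylboronic pinacol ester F6. Rhodium-catalysed conjugate addition of F6 to 20 ([Rh(OH)(cod)]2 3 mol %, dioxane/H2O, 40 °C, Hayashi–Miyaura reaction) runs under near-neutral conditions and should again add anti to the C5 substituent to give 23.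

**Further compounds**

F1 | step 12 | (2E,3R,4S)-4-hydroxy-N-methoxy-N-methyl-3-{(E)-2-[4-(TIPSO)phenyl]ethenyl}-2-{[4-(TIPSO)phenyl]methylidene}-7-[4-(TIPSO)phenyl]heptanamide | CON(C)C(=O)/C(=C/c1ccc(O[Si](C(C)C)(C(C)C)C(C)C)cc1)[C@@H](/C=C/c1ccc(O[Si](C(C)C)(C(C)C)C(C)C)cc1)[C@@H](O)CCCc1ccc(O[Si](C(C)C)(C(C)C)C(C)C)cc1
F2 | step 12 | triethylsilyl ether of F1 | CON(C)C(=O)/C(=C/c1ccc(O[Si](C(C)C)(C(C)C)C(C)C)cc1)[C@@H](/C=C/c1ccc(O[Si](C(C)C)(C(C)C)C(C)C)cc1)[C@@H](O[Si](CC)(CC)CC)CCCc1ccc(O[Si](C(C)C)(C(C)C)C(C)C)cc1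
F3 | step 12 | (1E,5S)-5-hydroxy-2-{(1E,3R,4S)-4-(triethylsilyloxy)-1,7-bis[4-(TIPSO)phenyl]hept-1-en-3-yl}-1,7-bis[4-(TIPSO)phenyl]hept-1-en-3-one | O=C(C[C@@H](O)CCc1ccc(O[Si](C(C)C)(C(C)C)C(C)C)cc1)/C(=C/c1ccc(O[Si](C(C)C)(C(C)C)C(C)C)cc1)[C@@H](/C=C/c1ccc(O[Si](C(C)C)(C(C)C)C(C)C)cc1)[C@@H](O[Si](CC)(CC)CC)CCCc1ccc(O[Si](C(C)C)(C(C)C)C(C)C)cc1
F4 | step 12 | (2S,3R,6S)-3-{(1E,3R,4S)-4-(triethylsilyloxy)-1,7-bis[4-(TIPSO)phenyl]hept-1-en-3-yl}-2-[4-(TIPSO)phenyl]-6-{2-[4-(TIPSO)phenyl]ethyl}oxan-4-one | CC(C)[Si](Oc1ccc(/C=C/[C@H]([C@@H]2[C@@H](c3ccc(O[Si](C(C)C)(C(C)C)C(C)C)cc3)O[C@@H](CCc3ccc(O[Si](C(C)C)(C(C)C)C(C)C)cc3)CC2=O)[C@@H](O[Si](CC)(CC)CC)CCCc2ccc(O[Si](C(C)C)(C(C)C)C(C)C)cc2)cc1)(C(C)C)C(C)C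
F5 | step 13 | (2S,3S,4S,6S)-3-{(1E,3R,4S)-4-(triethylsilyloxy)-1,7-bis[4-(TIPSO)phenyl]hept-1-en-3-yl}-2-[4-(TIPSO)phenyl]-6-{2-[4-(TIPSO)phenyl]ethyl}oxan-4-ol | CC(C)[Si](Oc1ccc(/C=C/[C@H]([C@@H]2[C@@H](c3ccc(O[Si](C(C)C)(C(C)C)C(C)C)cc3)O[C@@H](CCc3ccc(O[Si](C(C)C)(C(C)C)C(C)C)cc3)C[C@@H]2O)[C@@H](O[Si](CC)(CC)CC)CCCc2ccc(O[Si](C(C)C)(C(C)C)C(C)C)cc2)cc1)(C(C)C)C(C)C
F6 | step 10 | 4,4,5,5-tetramethyl-2-{(E)-2-[4-(TIPSO)phenyl]ethenyl}-1,3,2-dioxaborolane | CC1(C)OB(/C=C/c2ccc(O[Si](C(C)C)(C(C)C)C(C)C)cc2)OC1(C)C
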